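**Retrosynthetic overview**

1. The target is one epicatechin gallate (rings A, B, C) bonded from C4 to C6 of ring D of a second epicatechin gallate (rings D, E, F). The plan rests on upper ring C: its contiguous centres C2, C3 and C4 lie between O1 and C4a, and its O1–C2 and C3–C4 bonds are the two bonds formed when an o-quinone methide adds to an alkene.
2. Endgame: hydrogenolysis of all benzyl ethers and of a C8 bromine cap on ring D ⇐ galloylation of the lower 3-OH ⇐ desilylation.
3. Key disconnection: ring C ⇒ an o-hydroxybenzhydrol (ring A carbinol already bonded to C6 of ring D, so the interflavan bond exists before ring C) plus the (Z)-enol gallate of the ring B styrene, joined under a chiral Brønsted acid.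
4. Benzhydrol ⇒ C6 aryllithium of protected epicatechin plus protected 2,4,6-trihydroxybenzaldehyde. Halogenation of the protected flavan goes to C8, so C8 is capped with bromine and C6 is then iodinated and exchanged selectively. Enol ester ⇒ ruthenium-catalysed anti-Markovnikov addition of tri-O-benzylgallic acid to the aryl alkyne.
5. Ring order: rings A, B, D, E and F arrive intact; ring C is the only ring formed.

Key step: step 11

Assumption: the sense of induction of the chiral acid cannot be fixed in advance; the acid is used as the enantiomer that leads to the (2R,3R,4R) upper ring. 3,4-Bis(benzyloxy)benzaldehyde and 3,4,5-tris(benzyloxy)benzoic acid are taken as commercial.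

**Route**

Step 1
Reactants: 1 (−)-epicatechin
Product: 2 5,7,3',4'-tetra-O-benzyl-(−)-epicatechin
Conditions: BnBr (4.2 equiv), K2CO3, DMF, 0 °C to rt
Reagents that add atoms: benzyl bromide, BrCc1ccccc1
Why: Williamson etherification alkylates the four phenols under carbonate base, while the much less acidic secondary 3-OH stays free and neither stereocentre is touched.

Step 2
Reactants: 2 5,7,3',4'-tetra-O-benzyl-(−)-epicatechin
Product: 3 8-bromo-5,7,3',4'-tetra-O-benzyl-(−)-epicatechin
Conditions: NBS (1.0 equiv), CH2Cl2, −78 °C to rt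
Reagents that add atoms: N-bromosuccinimide, O=C1CCC(=O)N1Br
Why: Electrophilic aromatic bromination of the phloroglucinol-type ring of this ether takes C8 in preference to C6 and to the catechol ring, so C8 is made the capped position and C6 is addressed separately.

Step 3
Reactants: 3 8-bromo-5,7,3',4'-tetra-O-benzyl-(−)-epicatechin
Product: 4 8-bromo-5,7,3',4'-tetra-O-benzyl-3-O-(tert-butyldimethylsilyl)-(−)-epicatechin
Conditions: TBSCl, imidazole, DMF, rt to 40 °C
Reagents that add atoms: tert-butyldimethylsilyl chloride, CC(C)(C)[Si](C)(C)Cl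
Why: Imidazole-promoted silylation of the secondary 3-OH gives an ether that tolerates the aryllithium chemistry of step 7 and the acid of step 11.

Step 4
Reactants: 4 8-bromo-5,7,3',4'-tetra-O-benzyl-3-O-(tert-butyldimethylsilyl)-(−)-epicatechin
Product: 5 8-bromo-6-iodo-5,7,3',4'-tetra-O-benzyl-3-O-(tert-butyldimethylsilyl)-(−)-epicatechin
Conditions: NIS (1.1 equiv), DMF, rt, dark
Reagents that add atoms: N-iodosuccinimide, O=C1CCC(=O)N1I
Why: Electrophilic aromatic iodination can only take C6, the last open position of the ring and one activated by two ortho benzyloxy groups and the para ring oxygen, and it gives a C–I bond that exchanges with lithium far faster than the C8–Br bond.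

Step 5
Reactants: 6 2,4,6-trihydroxybenzaldehyde
Product: 7 2,4-bis(benzyloxy)-6-hydroxybenzaldehyde
Conditions: BnBr (2.1 equiv), K2CO3, DMF, rt
Reagents that add atoms: benzyl bromide, BrCc1ccccc1
Why: Williamson etherification takes the 4-OH and one ortho OH, while the second ortho OH is held back by its hydrogen bond to the aldehyde.

Step 6
Reactants: 7 2,4-bis(benzyloxy)-6-hydroxybenzaldehyde
Product: 8 2-(allyloxy)-4,6-bis(benzyloxy)benzaldehyde
Conditions: allyl bromide, K2CO3, DMF, 50 °C
Reagents that add atoms: allyl bromide, C=CCBr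
Why: Williamson allylation of the chelated phenol under more forcing conditions installs a group that cannot migrate to an alkoxide as an acyl or silyl group would and that can later be removed without acid.

Step 7
Reactants: 5 8-bromo-6-iodo-5,7,3',4'-tetra-O-benzyl-3-O-(tert-butyldimethylsilyl)-(−)-epicatechin; 8 2-(allyloxy)-4,6-bis(benzyloxy)benzaldehyde
Product: 10 allyl-protected benzhydrol [2-(allyloxy)-4,6-bis(benzyloxy)phenyl][8-bromo-5,7,3',4'-tetra-O-benzyl-3-O-TBS-epicatechin-6-yl]methanol as both carbinol epimers, via C6 aryllithium 9 (not isolated)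
Conditions: n-BuLi (1.05 equiv), THF, −78 °C; then 8, −78 to −40 °C; H2O quench
Reagents that add atoms: none
Why: Iodine–lithium exchange outruns bromine–lithium exchange and benzylic deprotonation at −78 °C and the aryllithium adds 1,2 to the aldehyde; the carbinol centre forms without control, which does not matter because it becomes the sp2 methide carbon in step 11.

Step 8
Reactants: 10 allyl-protected benzhydrol
Product: 11 o-hydroxybenzhydrol [2-hydroxy-4,6-bis(benzyloxy)phenyl][8-bromo-5,7,3',4'-tetra-O-benzyl-3-O-TBS-epicatechin-6-yl]methanol (both carbinol epimers)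
Conditions: Pd(PPh3)4 (5 mol%), morpholine, THF, rt; chromatography on Et3N-deactivated silica
Reagents that add atoms: none
Why: Tsuji–Trost-type deallylation, in which zerovalent palladium ionises the aryl allyl ether and morpholine traps the allyl fragment, frees the phenol under neutral conditions that leave the acid-labile carbinol, the benzyl ethers, the silyl ether and the aryl bromide alone.

Step 9
Reactants: 12 3,4-bis(benzyloxy)benzaldehyde
Product: 13 1,2-bis(benzyloxy)-4-ethynylbenzene
Conditions: dimethyl (1-diazo-2-oxopropyl)phosphonate, K2CO3, MeOH/THF, rt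
Reagents that add atoms: dimethyl (1-diazo-2-oxopropyl)phosphonate, CC(=O)C(=[N+]=[N-])P(=O)(OC)OC
Why: Seyferth–Gilbert homologation with the Ohira–Bestmann reagent converts an aryl aldehyde into the terminal alkyne under mild carbonate conditions.

Step 10
Reactants: 13 1,2-bis(benzyloxy)-4-ethynylbenzene; 14 3,4,5-tris(benzyloxy)benzoic acid
Product: 15 (Z)-2-[3,4-bis(benzyloxy)phenyl]ethenyl 3,4,5-tris(benzyloxy)benzoate
Conditions: [RuCl2(p-cymene)]2 (1 mol%), P(4-ClC6H4)3 (3 mol%), DMAP (4 mol%), toluene, 60 °C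
Reagents that add atoms: none
Why: Ruthenium-catalysed hydro-oxycarbonylation of a terminal alkyne proceeds through a ruthenium vinylidene that the carboxylate attacks at the carbon bound to the metal, which gives the anti-Markovnikov enol ester with (Z) geometry.

Step 11
Reactants: 11 o-hydroxybenzhydrol; 15 (Z)-2-[3,4-bis(benzyloxy)phenyl]ethenyl 3,4,5-tris(benzyloxy)benzoate
Product: 17 protected dimer 5,7,3',4'-tetra-O-benzyl-3-O-(tri-O-benzylgalloyl)epicatechin-(4β→6)-[8-bromo-5,7,3',4'-tetra-O-benzyl-3-O-TBS-epicatechin] having the (2R,3R,4R) upper ring C, via o-quinone methide 16 (not isolated)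
Conditions: TRIP [3,3'-bis(2,4,6-triisopropylphenyl)-1,1'-binaphthyl-2,2'-diyl hydrogen phosphate] (10 mol%; antipode chosen to give 17), 5 Å MS, toluene, 0 °C to rt; 11 added slowly to 15 (2.5 equiv)
Reagents that add atoms: none
Why: Proposed new method: the phosphoric acid ionises the doubly benzylic carbinol of 11 and, with loss of the phenol proton, gives the hydrogen-bonded o-quinone methide 16 (heterodiene O1=C8a–C4a=C4), which should combine with the enol ester 15 in an inverse-demand hetero-Diels–Alder reaction; the closest known reaction type is the chiral phosphoric acid catalysed [4+2] cycloaddition of o-quinone methides generated in situ from o-hydroxybenzhydrols with electron-rich styrenes, and a β-acyloxystyrene has not been shown as the 2π partner. Upper ring C is closed by this single concerted but asynchronous [4+2] cycloaddition, the C3–C4 bond running ahead of the O1–C2 bond because the 3,4-bis(benzyloxy)phenyl group is a stronger donor than the acyloxy group and so makes C3 the nucleophilic carbon and C2 the carbon that takes O1. C2 and C3 are set relative to each other by suprafacial transfer of the (Z)-alkene geometry, which places the aryl group and the gallate cis. C4 is set by the methide geometry and the mode of approach: the peri C5 benzyloxy group of ring A forces ring D into the inside (Z) position, and endo approach of the dienophile, the mode preferred by styrenes, then puts ring D trans to the gallate. The absolute configuration of all three centres follows from the face of 16 that the 2,4,6-triisopropylphenyl walls of the bound acid leave open, the remote centres of the lower unit giving little bias, so that the minor face isomer is a diastereomer and should be separable. The step needs cycloaddition to outrun arylation of 16 by the free C6 and C8 positions of another ring A and needs the closure to stay concerted, for which slow addition of 11 to an excess of 15, molecular sieves and a non-polar solvent are used.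

Step 12
Reactants: 17 protected dimer (upper 3-O-gallate, lower 3-O-TBS, C8 bromide)
Product: 18 protected dimer with free lower 3-OH
Conditions: TBAF, AcOH, THF, rt
Reagents that add atoms: none
Why: Fluoride-induced desilylation buffered with acetic acid frees the lower 3-OH without touching the upper gallate ester, which is too far away to migrate.

Step 13
Reactants: 18 protected dimer with free lower 3-OH; 14 3,4,5-tris(benzyloxy)benzoic acid
Product: 19 perbenzylated C8-bromo bis-gallate
Conditions: DCC, DMAP, CH2Cl2, rt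
Reagents that add atoms: none
Why: Steglich esterification acylates the secondary lower 3-OH with retention, since the C–O bond of the alcohol is not broken.

Step 14
Reactants: 19 perbenzylated C8-bromo bis-gallate
Product: 20 procyanidin B-5 3,3'-di-O-gallate
Conditions: H2 (1 atm), Pd(OH)2/C, Et3N (1.1 equiv), THF/MeOH/H2O, rt
Reagents that add atoms: none
Why: Catalytic hydrogenolysis cleaves the fourteen benzyl ethers and the C8–Br bond in one operation, the amine taking up the hydrogen bromide so that the acid-labile interflavan bond and the five stereocentres are left as they are.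

**Compound list**

1 | (−)-epicatechin | O[C@@H]1Cc2c(O)cc(O)cc2O[C@@H]1c1ccc(O)c(O)c1 | starting material
2 | 5,7,3',4'-tetra-O-benzyl-(−)-epicatechin | O[C@@H]1Cc2c(OCc3ccccc3)cc(OCc3ccccc3)cc2O[C@@H]1c1ccc(OCc2ccccc2)c(OCc2ccccc2)c1 | intermediate
3 | 8-bromo-5,7,3',4'-tetra-O-benzyl-(−)-epicatechin | O[C@@H]1Cc2c(OCc3ccccc3)cc(OCc3ccccc3)c(Br)c2O[C@@H]1c1ccc(OCc2ccccc2)c(OCc2ccccc2)c1 | intermediate
4 | 8-bromo-5,7,3',4'-tetra-O-benzyl-3-O-(tert-butyldimethylsilyl)-(−)-epicatechin | CC(C)(C)[Si](C)(C)O[C@@H]1Cc2c(OCc3ccccc3)cc(OCc3ccccc3)c(Br)c2O[C@@H]1c1ccc(OCc2ccccc2)c(OCc2ccccc2)c1 | intermediate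
5 | 8-bromo-6-iodo-5,7,3',4'-tetra-O-benzyl-3-O-(tert-butyldimethylsilyl)-(−)-epicatechin | CC(C)(C)[Si](C)(C)O[C@@H]1Cc2c(OCc3ccccc3)c(I)c(OCc3ccccc3)c(Br)c2O[C@@H]1c1ccc(OCc2ccccc2)c(OCc2ccccc2)c1 | intermediate
6 | 2,4,6-trihydroxybenzaldehyde | O=Cc1c(O)cc(O)cc1O | starting material
7 | 2,4-bis(benzyloxy)-6-hydroxybenzaldehyde | O=Cc1c(O)cc(OCc2ccccc2)cc1OCc1ccccc1 | intermediate
8 | 2-(allyloxy)-4,6-bis(benzyloxy)benzaldehyde | C=CCOc1cc(OCc2ccccc2)cc(OCc2ccccc2)c1C=O | intermediate
9 | C6 aryllithium: 8-bromo-6-lithio-5,7,3',4'-tetra-O-benzyl-3-O-TBS-epicatechin | CC(C)(C)[Si](C)(C)O[C@@H]1Cc2c(OCc3ccccc3)c([Li])c(OCc3ccccc3)c(Br)c2O[C@@H]1c1ccc(OCc2ccccc2)c(OCc2ccccc2)c1 | intermediate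
10 | allyl-protected benzhydrol: [2-(allyloxy)-4,6-bis(benzyloxy)phenyl][8-bromo-5,7,3',4'-tetra-O-benzyl-3-O-TBS-epicatechin-6-yl]methanol, both carbinol epimers | OC(c1c(OCC=C)cc(OCc2ccccc2)cc1OCc1ccccc1)c1c(OCc2ccccc2)c(Br)c2c(c1OCc1ccccc1)C[C@@H](O[Si](C)(C)C(C)(C)C)[C@@H](c1ccc(OCc3ccccc3)c(OCc3ccccc3)c1)O2 | intermediate
11 | o-hydroxybenzhydrol: [2-hydroxy-4,6-bis(benzyloxy)phenyl][8-bromo-5,7,3',4'-tetra-O-benzyl-3-O-TBS-epicatechin-6-yl]methanol, both carbinol epimers | OC(c1c(O)cc(OCc2ccccc2)cc1OCc1ccccc1)c1c(OCc2ccccc2)c(Br)c2c(c1OCc1ccccc1)C[C@@H](O[Si](C)(C)C(C)(C)C)[C@@H](c1ccc(OCc3ccccc3)c(OCc3ccccc3)c1)O2 | intermediate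
12 | 3,4-bis(benzyloxy)benzaldehyde | O=Cc1ccc(OCc2ccccc2)c(OCc2ccccc2)c1 | starting material
13 | 1,2-bis(benzyloxy)-4-ethynylbenzene | C#Cc1ccc(OCc2ccccc2)c(OCc2ccccc2)c1 | intermediate
14 | 3,4,5-tris(benzyloxy)benzoic acid | OC(=O)c1cc(OCc2ccccc2)c(OCc2ccccc2)c(OCc2ccccc2)c1 | starting material
15 | (Z)-2-[3,4-bis(benzyloxy)phenyl]ethenyl 3,4,5-tris(benzyloxy)benzoate | O=C(O/C=C\c1ccc(OCc2ccccc2)c(OCc2ccccc2)c1)c1cc(OCc2ccccc2)c(OCc2ccccc2)c(OCc2ccccc2)c1 | intermediate
16 | o-quinone methide: 3,5-bis(benzyloxy)cyclohexa-2,4-dien-1-one carrying at C6 the (Z)-methylidene bonded to C6 of the 8-bromo-tetra-O-benzyl-3-O-TBS-epicatechin unit (ring D syn to the carbonyl oxygen) | O=C1C=C(OCc2ccccc2)C=C(OCc2ccccc2)/C1=C/c1c(OCc2ccccc2)c(Br)c2c(c1OCc1ccccc1)C[C@@H](O[Si](C)(C)C(C)(C)C)[C@@H](c1ccc(OCc3ccccc3)c(OCc3ccccc3)c1)O2 | intermediate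
17 | protected dimer: 5,7,3',4'-tetra-O-benzyl-3-O-(tri-O-benzylgalloyl)epicatechin-(4β→6)-[8-bromo-5,7,3',4'-tetra-O-benzyl-3-O-TBS-epicatechin], upper ring C (2R,3R,4R), 2,3-cis-3,4-trans | O=C(O[C@@H]1[C@@H](c2c(OCc4ccccc4)c(Br)c3c(c2OCc2ccccc2)C[C@@H](O[Si](C)(C)C(C)(C)C)[C@@H](c2ccc(OCc4ccccc4)c(OCc4ccccc4)c2)O3)c2c(OCc3ccccc3)cc(OCc3ccccc3)cc2O[C@@H]1c1ccc(OCc2ccccc2)c(OCc2ccccc2)c1)c1cc(OCc2ccccc2)c(OCc2ccccc2)c(OCc2ccccc2)c1 | intermediate
18 | protected dimer with free lower 3-OH (upper 3-O-gallate, C8 bromide kept) | O=C(O[C@@H]1[C@@H](c2c(OCc4ccccc4)c(Br)c3c(c2OCc2ccccc2)C[C@@H](O)[C@@H](c2ccc(OCc4ccccc4)c(OCc4ccccc4)c2)O3)c2c(OCc3ccccc3)cc(OCc3ccccc3)cc2O[C@@H]1c1ccc(OCc2ccccc2)c(OCc2ccccc2)c1)c1cc(OCc2ccccc2)c(OCc2ccccc2)c(OCc2ccccc2)c1 | intermediate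
19 | perbenzylated C8-bromo bis-gallate: 17 with the lower 3-O-TBS replaced by 3-O-(tri-O-benzylgalloyl) | O=C(O[C@@H]1[C@@H](c2c(OCc4ccccc4)c(Br)c3c(c2OCc2ccccc2)C[C@@H](OC(=O)c2cc(OCc4ccccc4)c(OCc4ccccc4)c(OCc4ccccc4)c2)[C@@H](c2ccc(OCc4ccccc4)c(OCc4ccccc4)c2)O3)c2c(OCc3ccccc3)cc(OCc3ccccc3)cc2O[C@@H]1c1ccc(OCc2ccccc2)c(OCc2ccccc2)c1)c1cc(OCc2ccccc2)c(OCc2ccccc2)c(OCc2ccccc2)c1 | intermediate
20 | procyanidin B-5 3,3'-di-O-gallate | O=C(O[C@@H]1[C@@H](c2c(O)cc3c(c2O)C[C@@H](OC(=O)c2cc(O)c(O)c(O)c2)[C@@H](c2ccc(O)c(O)c2)O3)c2c(O)cc(O)cc2O[C@@H]1c1ccc(O)c(O)c1)c1cc(O)c(O)c(O)c1 | target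

**Count**

Total steps: 14. Longest linear sequence: 10 steps (steps 1, 2, 3, 4, 7, 8, 11, 12, 13, 14).

**Three steps most likely to fail**

1. Step 11 (carries the label). Several processes could defeat it:
 - The doubly aryl-stabilised methide may be too weak an electrophile for the acyloxy-deactivated alkene and be consumed by arylation from ring A of another molecule.
 - The closure may turn stepwise, with rotation or acyloxonium participation in the benzylic cation eroding the 2,3-cis relation.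
 - Control of methide geometry or of endo against exo approach may be poor, giving the 3,4-cis isomer.
 - Facial control by the acid may be weak.

 Fallback (known chemistry): Lewis-acid-promoted interflavan coupling with halogen caps on both partners. It sets out from 3 and 4 and returns to the route at 20. Compound 3 is oxidised at C4 with DDQ in the presence of 2-ethoxyethanol (CH2Cl2, rt) to 8-bromo-4β-(2-ethoxyethoxy)-5,7,3',4'-tetra-O-benzylepicatechin F1. Esterification with 14 (DCC, DMAP, CH2Cl2) gives its 3-O-(tri-O-benzylgalloyl) ester F2. TMSOTf (CH2Cl2, −78 °C) ionises C4 of F2 in the presence of an excess of 4. With C8 of both partners capped, only C6 of 4 can take the cation, and approach anti to the participating 3-acyloxy group should give the 4β bond. The product is the dibromo dimer F3, the analogue of 17 with a second bromine at C8 of ring A. TBAF/AcOH gives the lower alcohol F4, and DCC/DMAP with 14 gives the dibromo bis-gallate F5. Hydrogenolysis as in step 14, with Et3N raised to 2.2 equiv, removes both bromines and all benzyl groups to give 20.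

2. Step 7. The di-ortho-substituted aryllithium may add too slowly to the electron-rich, di-ortho-substituted aldehyde and decay on warming by benzylic proton transfer or Wittig rearrangement. The sensitive carbinol may also ionise during isolation.

 Fallback: acylation followed by reduction. It sets out from 8 and 5 and returns at 10. Pinnick oxidation of 8 (NaClO2, NaH2PO4, 2-methyl-2-butene, t-BuOH/H2O) gives 2-(allyloxy)-4,6-bis(benzyloxy)benzoic acid F6. Oxalyl chloride with catalytic DMF (CH2Cl2) gives 2-(allyloxy)-4,6-bis(benzyloxy)benzoyl chloride F7, a far stronger electrophile than the aldehyde. Aryllithium 9, made from 5 as in step 7, is acylated by F7 at −78 °C to the benzophenone F8, which is robust and can be purified. LiAlH4 (THF, 0 °C) reduces F8 to 10.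

3. Step 14. Cleavage of fourteen benzyl ethers may stall as bromide and amine slow the catalyst. The interflavan bond may be cleaved by acid if the hydrogen bromide is not fully taken up. The free polyphenol may oxidise in air while base is present.

 Fallback: remove the bromine by radical reduction before the hydrogenolysis. It sets out from 19 and returns at 20. Bu3SnH and AIBN (toluene, 90 °C) give the bromine-free perbenzylated bis-gallate F9. H2 over Pd(OH)2/C in THF/MeOH/H2O without base then gives 20.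

**Further compounds**

F1 | step 11 | 8-bromo-4β-(2-ethoxyethoxy)-5,7,3',4'-tetra-O-benzylepicatechin | O[C@@H]1[C@@H](OCCOCC)c2c(OCc3ccccc3)cc(OCc3ccccc3)c(Br)c2O[C@@H]1c1ccc(OCc2ccccc2)c(OCc2ccccc2)c1
F2 | step 11 | 8-bromo-4β-(2-ethoxyethoxy)-5,7,3',4'-tetra-O-benzyl-3-O-(tri-O-benzylgalloyl)epicatechin | O=C(O[C@@H]1[C@@H](OCCOCC)c2c(OCc3ccccc3)cc(OCc3ccccc3)c(Br)c2O[C@@H]1c1ccc(OCc2ccccc2)c(OCc2ccccc2)c1)c1cc(OCc2ccccc2)c(OCc2ccccc2)c(OCc2ccccc2)c1
F3 | step 11 | dibromo dimer: 17 with an additional bromine at C8 of ring A | O=C(O[C@@H]1[C@@H](c2c(OCc4ccccc4)c(Br)c3c(c2OCc2ccccc2)C[C@@H](O[Si](C)(C)C(C)(C)C)[C@@H](c2ccc(OCc4ccccc4)c(OCc4ccccc4)c2)O3)c2c(OCc3ccccc3)cc(OCc3ccccc3)c(Br)c2O[C@@H]1c1ccc(OCc2ccccc2)c(OCc2ccccc2)c1)c1cc(OCc2ccccc2)c(OCc2ccccc2)c(OCc2ccccc2)c1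
F4 | step 11 | dibromo dimer with free lower 3-OH | O=C(O[C@@H]1[C@@H](c2c(OCc4ccccc4)c(Br)c3c(c2OCc2ccccc2)C[C@@H](O)[C@@H](c2ccc(OCc4ccccc4)c(OCc4ccccc4)c2)O3)c2c(OCc3ccccc3)cc(OCc3ccccc3)c(Br)c2O[C@@H]1c1ccc(OCc2ccccc2)c(OCc2ccccc2)c1)c1cc(OCc2ccccc2)c(OCc2ccccc2)c(OCc2ccccc2)c1
F5 | step 11 | perbenzylated dibromo bis-gallate | O=C(O[C@@H]1[C@@H](c2c(OCc4ccccc4)c(Br)c3c(c2OCc2ccccc2)C[C@@H](OC(=O)c2cc(OCc4ccccc4)c(OCc4ccccc4)c(OCc4ccccc4)c2)[C@@H](c2ccc(OCc4ccccc4)c(OCc4ccccc4)c2)O3)c2c(OCc3ccccc3)cc(OCc3ccccc3)c(Br)c2O[C@@H]1c1ccc(OCc2ccccc2)c(OCc2ccccc2)c1)c1cc(OCc2ccccc2)c(OCc2ccccc2)c(OCc2ccccc2)c1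
F6 | step 7 | 2-(allyloxy)-4,6-bis(benzyloxy)benzoic acid | OC(=O)c1c(OCC=C)cc(OCc2ccccc2)cc1OCc1ccccc1
F7 | step 7 | 2-(allyloxy)-4,6-bis(benzyloxy)benzoyl chloride | ClC(=O)c1c(OCC=C)cc(OCc2ccccc2)cc1OCc1ccccc1
F8 | step 7 | benzophenone: [2-(allyloxy)-4,6-bis(benzyloxy)phenyl][8-bromo-5,7,3',4'-tetra-O-benzyl-3-O-TBS-epicatechin-6-yl]methanone | O=C(c1c(OCC=C)cc(OCc2ccccc2)cc1OCc1ccccc1)c1c(OCc2ccccc2)c(Br)c2c(c1OCc1ccccc1)C[C@@H](O[Si](C)(C)C(C)(C)C)[C@@H](c1ccc(OCc3ccccc3)c(OCc3ccccc3)c1)O2
F9 | step 14 | bromine-free perbenzylated bis-gallate | O=C(O[C@@H]1[C@@H](c2c(OCc4ccccc4)cc3c(c2OCc2ccccc2)C[C@@H](OC(=O)c2cc(OCc4ccccc4)c(OCc4ccccc4)c(OCc4ccccc4)c2)[C@@H](c2ccc(OCc4ccccc4)c(OCc4ccccc4)c2)O3)c2c(OCc3ccccc3)cc(OCc3ccccc3)cc2O[C@@H]1c1ccc(OCc2ccccc2)c(OCc2ccccc2)c1)c1cc(OCc2ccccc2)c(OCc2ccccc2)c(OCc2ccccc2)c1
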